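**Plan**
Labdane numbering is used (ring A = C1–C5/C10, ring B = C5–C10, side chain C11–C16; β is the face of the C10 methyl group).
Retrosynthesis cuts, in this order: the N–Boc bond, C12–C13 (alkylborane/lactam enol triflate coupling), C9–C11 (vinyl addition to a C9 ketone), then C1–C10 and C4–C5 together (Diels–Alder).
Enabling feature: ring B carries para oxygens at C6 and C9 and methyl groups at C8 and C10, so it is 2,6-dimethyl-1,4-benzoquinone; ring A with its gem-dimethyl C4 is 4-methylpenta-1,3-diene.
Forward: ring B is bought as the quinone, ring A is closed on it by the cycloaddition (cis-fused), C9 receives the two-carbon chain, the ring fusion is turned trans, and the preformed lactam ring is coupled on last.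
Stereochemistry: the chiral catalyst sets C10; the cis-fused fold steers H2 (C8) and the vinyl group (C9) to the β face; C5 is equilibrated to trans through the C6 ketone; C6 arises from hydride attack on the α face, opposite the two axial methyl groups.

Key step: step 1

Remark (assumption): the (R)-diphenylprolinol-derived oxazaborolidinium ion is taken to give the (4aR,8aS) adduct 3; should the sense of induction be the opposite, the (S)-catalyst is used with no other change.

**Step 1**
Reactants: 1 2,6-dimethyl-1,4-benzoquinone; 2 4-methylpenta-1,3-diene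
Product: 3 (4aR,8aS)-2,5,5,8a-tetramethyl-4a,5,8,8a-tetrahydronaphthalene-1,4-dione (cis-fused ene-dione: 5β-H, 10β-methyl, C6 and C9 ketones, Δ2 and Δ7)
Conditions: (R)-3,3-diphenyl-1-(o-tolyl)tetrahydro-1H,3H-pyrrolo[1,2-c][1,3,2]oxazaborole (20 mol%, from (R)-diphenylprolinol and tri-o-tolylboroxine), HNTf2 (20 mol%), 2 (5 equiv), CH2Cl2, −78 → −40 °C
Reagents that add atoms: none
Why: The protonated oxazaborolidine is a cationic chiral Lewis acid that binds the C6 carbonyl of 1 (the one flanked by two C–H bonds) and lowers the LUMO of the adjacent C5=C10 bond, to which diene 2 adds in a concerted but asynchronous [4+2] cycloaddition; the closest known reaction type is the oxazaborolidinium-catalysed Diels–Alder reaction of 2,6-disubstituted benzoquinones with 1,3-dienes. Ring A closes by this intermolecular cycloaddition, both σ bonds (C1–C10 and C4–C5) forming on one face of the quinone, so the ring fusion is cis. C10 is set in absolute terms because the catalyst tells apart the two mirror-related C=C bonds of 1 and shields one face of the bound one; C5 follows from the suprafacial addition and is inverted in step 8. The required regiochemistry is secured electronically and sterically: the unsubstituted, more nucleophilic diene terminus bonds to the methyl-bearing β-carbon (C10) and the dimethyl terminus to the C–H carbon (C5), so no bond joins two fully substituted carbons. The weak point is the cis-methyl group of 2, which disfavours the s-cis conformer; the strongly activating triflimide catalyst, excess diene and a temperature ramp are meant to offset it.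

**Step 2**
Reactants: 3 cis-fused ene-dione
Product: 4 (5βH)-6α-hydroxy-4,4,8,10β-tetramethyldecalin-2,7-dien-9-one
Conditions: NaBH4 (1 equiv), CeCl3·7H2O, MeOH, −78 °C
Reagents that add atoms: none
Why: In this Luche reduction the cerium-assisted borohydride should attack the less hindered C6 carbonyl (C9 lies between the C8 methyl and quaternary C10) in 1,2-fashion from the convex β face, giving the 6α-alcohol, whose configuration is only temporary because C6 is re-oxidised in step 7.

**Step 3**
Reactants: 4 6α-hydroxy dienone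
Product: 5 (5βH)-6α-(tert-butyldimethylsilyloxy)-4,4,8,10β-tetramethyldecalin-2,7-dien-9-one
Conditions: TBSOTf, 2,6-lutidine, CH2Cl2, −78 → 0 °C
Reagents that add atoms: tert-butyldimethylsilyl triflate, CC(C)(C)[Si](C)(C)OS(=O)(=O)C(F)(F)F
Why: Silylation of the secondary allylic alcohol with the silyl triflate masks C6 for the hydrogenation and the organometallic step and creates no stereocentre.

**Step 4**
Reactants: 5 silyl ether
Product: 6 (5βH)-6α-(tert-butyldimethylsilyloxy)-4,4,8α,10β-tetramethyldecalin-9-one
Conditions: H2 (1–3 atm), Pd/C, EtOAc, rt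
Reagents that add atoms: none
Why: Heterogeneous catalytic hydrogenation saturates the ring A alkene and the enone C7=C8 bond, the catalyst surface being expected to reach the enone from the convex β face, away from ring A and the 6α-silyloxy group, so that H enters at C8β (8α-methyl); this centre stays correctable by enolisation of the C9 ketone, the 8α-methyl epimer being the one with the silyloxy and methyl groups of ring B both equatorial.

**Step 5**
Reactants: 6 saturated C9 ketone; 7 vinylmagnesium bromide
Product: 8 (5βH)-6α-(tert-butyldimethylsilyloxy)-9α-hydroxy-4,4,8α,10β-tetramethyl-9β-vinyldecalin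
Conditions: CH2=CHMgBr, anhydrous CeCl3, THF, −78 → 0 °C
Reagents that add atoms: none
Why: 1,2-Addition of the weakly basic vinylcerium reagent to a hindered, enolisable ketone of the 2,2,6-trisubstituted cyclohexanone type should take place on the convex β face, because ring A and C4 with its methyl groups close the α face of C9 in the cis-fused ketone, giving the 9β-vinyl 9α-alcohol.

**Step 6**
Reactants: 8 silyl ether
Product: 9 (5βH)-4,4,8α,10β-tetramethyl-9β-vinyldecalin-6α,9α-diol
Conditions: Bu4NF, THF, rt → 40 °C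
Reagents that add atoms: none
Why: Fluoride-mediated desilylation frees the C6 hydroxyl without touching the tertiary allylic alcohol or any stereocentre.

**Step 7**
Reactants: 9 diol
Product: 10 (5βH)-9α-hydroxy-4,4,8α,10β-tetramethyl-9β-vinyldecalin-6-one (cis-fused)
Conditions: Dess–Martin periodinane, NaHCO3, CH2Cl2, rt
Reagents that add atoms: none
Why: Dess–Martin oxidation converts only the secondary alcohol into the ketone under buffered conditions that neither epimerise C5 nor transpose the tertiary allylic alcohol.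

**Step 8**
Reactants: 10 cis-fused 6-ketone
Product: 11 (5αH)-9α-hydroxy-4,4,8α,10β-tetramethyl-9β-vinyldecalin-6-one (trans-fused)
Conditions: NaOMe, MeOH, 50 °C
Reagents that add atoms: none
Why: Base-mediated epimerisation through the C5 enolate of the C6 ketone (H5 lies on the exposed convex face) should move the ring fusion to trans, where ring B is a chair with the 8-methyl and vinyl groups equatorial, whereas either chair of the cis isomer forces a quaternary carbon or the 8-methyl into a syn-axial clash; C8 and C9 are not enolisable and keep their configuration.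

**Step 9**
Reactants: 11 trans-fused 6-ketone
Product: 12 (5αH)-4,4,8α,10β-tetramethyl-9β-vinyldecalin-6β,9α-diol
Conditions: NaBH4, MeOH, 0 °C
Reagents that add atoms: none
Why: In this borohydride reduction the β face of C6 is screened by the syn-axial C10 methyl and the axial C4 methyl, so hydride should enter equatorially from the α face and give the axial 6β-alcohol.

**Step 10**
Reactants: 12 6β,9α-diol
Product: 13 (5αH)-6β-acetoxy-9α-hydroxy-4,4,8α,10β-tetramethyl-9β-vinyldecalin
Conditions: Ac2O, DMAP, pyridine, 60 °C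
Reagents that add atoms: acetic anhydride, CC(=O)OC(C)=O
Why: DMAP-catalysed acylation acetylates the secondary 6β-hydroxyl, axial but accessible, while the tertiary 9α-hydroxyl flanked by C8 and C10 stays free.

**Step 11**
Reactants: 14 tert-butyl 2,4-dioxopyrrolidine-1-carboxylate
Product: 15 tert-butyl 2-oxo-4-(trifluoromethylsulfonyloxy)-2,5-dihydro-1H-pyrrole-1-carboxylate
Conditions: Tf2O, Et3N, CH2Cl2, −78 → 0 °C
Reagents that add atoms: triflic anhydride, O=S(=O)(OS(=O)(=O)C(F)(F)F)C(F)(F)F
Why: O-Sulfonylation of the enol form of the β-keto lactam (enol triflate formation) gives the sp2 coupling partner that already holds the complete lactam ring.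

**Step 12**
Reactants: 13 vinyl carbinol acetate; 15 lactam enol triflate
Product: 17 tert-butyl 4-[2-((5αH)-6β-acetoxy-9α-hydroxy-4,4,8α,10β-tetramethyldecalin-9β-yl)ethyl]-2-oxo-2,5-dihydro-1H-pyrrole-1-carboxylate, via the B-alkyl-9-borabicyclononane 16 (not isolated)
Conditions: 9-BBN (3 equiv), THF, rt → 50 °C; then 15, Pd(dppf)Cl2 (10 mol%), AsPh3, Cs2CO3, DMF/H2O, rt
Reagents that add atoms: 9-borabicyclo[3.3.1]nonane, C1CC2CCCC(C1)B2 (its boron unit is carried in 16 only and is lost on coupling)
Why: Anti-Markovnikov hydroboration of the terminal vinyl group by 9-BBN followed by B-alkyl Suzuki–Miyaura coupling with the electron-poor enol triflate joins C12 to C13 and brings in the lactam ring without forming a stereocentre.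

**Step 13**
Reactants: 17 N-Boc lactam
Product: 18 4-[2-((5αH)-6β-acetoxy-9α-hydroxy-4,4,8α,10β-tetramethyldecalin-9β-yl)ethyl]-1,5-dihydro-2H-pyrrol-2-one, (5S,6R,8R,9R,10S), the target
Conditions: Mg(ClO4)2 (20 mol%), MeCN, 50 °C
Reagents that add atoms: none
Why: Mg(ClO4)2-promoted cleavage of the N-acyl carbamate (Boc removal from a lactam nitrogen) is selective for imide-type Boc groups and avoids protic acid that could ionise the tertiary C9 alcohol.

**Compound list**
1 | 2,6-dimethyl-1,4-benzoquinone | CC1=CC(=O)C=C(C)C1=O | starting material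
2 | 4-methylpenta-1,3-diene | C=CC=C(C)C | starting material
3 | (4aR,8aS)-2,5,5,8a-tetramethyl-4a,5,8,8a-tetrahydronaphthalene-1,4-dione | O=C1C=C(C)C(=O)[C@@]2(C)CC=CC(C)(C)[C@@H]12 | intermediate
4 | (5βH)-6α-hydroxy-4,4,8,10β-tetramethyldecalin-2,7-dien-9-one | O[C@H]1C=C(C)C(=O)[C@@]2(C)CC=CC(C)(C)[C@@H]12 | intermediate
5 | (5βH)-6α-(tert-butyldimethylsilyloxy)-4,4,8,10β-tetramethyldecalin-2,7-dien-9-one | CC(C)(C)[Si](C)(C)O[C@H]1C=C(C)C(=O)[C@@]2(C)CC=CC(C)(C)[C@@H]12 | intermediate
6 | (5βH)-6α-(tert-butyldimethylsilyloxy)-4,4,8α,10β-tetramethyldecalin-9-one | CC(C)(C)[Si](C)(C)O[C@H]1C[C@@H](C)C(=O)[C@@]2(C)CCCC(C)(C)[C@@H]12 | intermediate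
7 | vinylmagnesium bromide | C=C[Mg]Br | starting material
8 | (5βH)-6α-(tert-butyldimethylsilyloxy)-9α-hydroxy-4,4,8α,10β-tetramethyl-9β-vinyldecalin | CC(C)(C)[Si](C)(C)O[C@H]1C[C@@H](C)[C@](O)(C=C)[C@@]2(C)CCCC(C)(C)[C@@H]12 | intermediate
9 | (5βH)-4,4,8α,10β-tetramethyl-9β-vinyldecalin-6α,9α-diol | O[C@H]1C[C@@H](C)[C@](O)(C=C)[C@@]2(C)CCCC(C)(C)[C@@H]12 | intermediate
10 | (5βH)-9α-hydroxy-4,4,8α,10β-tetramethyl-9β-vinyldecalin-6-one | O=C1C[C@@H](C)[C@](O)(C=C)[C@@]2(C)CCCC(C)(C)[C@@H]12 | intermediate
11 | (5αH)-9α-hydroxy-4,4,8α,10β-tetramethyl-9β-vinyldecalin-6-one | O=C1C[C@@H](C)[C@](O)(C=C)[C@@]2(C)CCCC(C)(C)[C@H]12 | intermediate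
12 | (5αH)-4,4,8α,10β-tetramethyl-9β-vinyldecalin-6β,9α-diol | O[C@@H]1C[C@@H](C)[C@](O)(C=C)[C@@]2(C)CCCC(C)(C)[C@H]12 | intermediate
13 | (5αH)-6β-acetoxy-9α-hydroxy-4,4,8α,10β-tetramethyl-9β-vinyldecalin | CC(=O)O[C@@H]1C[C@@H](C)[C@](O)(C=C)[C@@]2(C)CCCC(C)(C)[C@H]12 | intermediate
14 | tert-butyl 2,4-dioxopyrrolidine-1-carboxylate | CC(C)(C)OC(=O)N1CC(=O)CC1=O | starting material
15 | tert-butyl 2-oxo-4-(trifluoromethylsulfonyloxy)-2,5-dihydro-1H-pyrrole-1-carboxylate | CC(C)(C)OC(=O)N1CC(OS(=O)(=O)C(F)(F)F)=CC1=O | intermediate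
16 | (5αH)-6β-acetoxy-9β-[2-(9-borabicyclo[3.3.1]nonan-9-yl)ethyl]-9α-hydroxy-4,4,8α,10β-tetramethyldecalin | CC(=O)O[C@@H]1C[C@@H](C)[C@](O)(CCB2C3CCCC2CCC3)[C@@]2(C)CCCC(C)(C)[C@H]12 | intermediate
17 | tert-butyl 4-[2-((5αH)-6β-acetoxy-9α-hydroxy-4,4,8α,10β-tetramethyldecalin-9β-yl)ethyl]-2-oxo-2,5-dihydro-1H-pyrrole-1-carboxylate | CC(=O)O[C@@H]1C[C@@H](C)[C@](O)(CCC2=CC(=O)N(C(=O)OC(C)(C)C)C2)[C@@]2(C)CCCC(C)(C)[C@H]12 | intermediate
18 | 4-[2-((5αH)-6β-acetoxy-9α-hydroxy-4,4,8α,10β-tetramethyldecalin-9β-yl)ethyl]-1,5-dihydro-2H-pyrrol-2-one | CC(=O)O[C@@H]1C[C@@H](C)[C@](O)(CCC2=CC(=O)NC2)[C@@]2(C)CCCC(C)(C)[C@H]12 | target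

**Step count**
Total: 13 steps. Longest linear sequence: 12 steps (steps 1–10, 12 and 13); step 11 prepares the coupling partner.

**Steps most likely to fail**

Step 1. The cycloaddition may be sluggish because the cis-methyl group keeps the diene out of the s-cis conformation, and the diene may oligomerise under the cationic catalyst or the enantioselectivity may erode at the higher temperature then needed. The fallback sets out from 1 and keeps the same bond formation with a more electron-rich diene. Mesityl oxide is converted with LiN(iPr)2 and iPr3SiOTf into triisopropyl[(4-methylpenta-1,3-dien-2-yl)oxy]silane F1, which should add to 1 under the same catalyst, its CH2 terminus again bonding to C10, to give the cis-fused ene-dione carrying a C2 silyl enol ether F2. Luche reduction as in step 2 gives the 6α-alcohol F3, and silylation as in step 3 gives the 6α-tert-butyldimethylsilyl ether F4. CsF and PhNTf2 in DME then exchange the silyl enol ether for the C2 enol triflate F5, and Pd(OAc)2, PPh3, HCO2H and Bu3N reduce the triflate to the Δ2 alkene, which is compound 5, where the route is rejoined.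

Step 5. Addition to the doubly flanked C9 ketone may be slow, so that enolisation at C8 or attack from the concave face competes. The fallback sets out from 6 and brings in the two carbons as a slimmer sp nucleophile: ethynylmagnesium bromide with anhydrous CeCl3 in THF should give the 9β-ethynyl 9α-carbinol F6, and semihydrogenation over Pd/CaCO3 poisoned with Pb(OAc)2 in the presence of quinoline returns to 8.

Step 12. Transmetalation of the hindered alkylborane, which can be held as a cyclic borinate by the C9 oxygen, may be slow, and the aqueous base may meanwhile hydrolyse the enol triflate or the acetate. The fallback sets out from 13 and replaces the boron-to-palladium transfer by a radical capture at nickel. Hydroboration with 9-BBN followed by NaBO3·4H2O oxidation gives the primary alcohol (5αH)-6β-acetoxy-9α-hydroxy-9β-(2-hydroxyethyl)-4,4,8α,10β-tetramethyldecalin F7. I2, PPh3 and imidazole convert it into the iodide (5αH)-6β-acetoxy-9α-hydroxy-9β-(2-iodoethyl)-4,4,8α,10β-tetramethyldecalin F8. Reductive cross-electrophile coupling of F8 with 15 (NiBr2(dme), 4,4'-di-tert-butyl-2,2'-bipyridine, Mn powder, DMA) gives 17, where the route is rejoined.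

**Further compounds**
F1 | step 1 | triisopropyl[(4-methylpenta-1,3-dien-2-yl)oxy]silane | CC(C)=CC(=C)O[Si](C(C)C)(C(C)C)C(C)C
F2 | step 1 | (5βH)-4,4,8,10β-tetramethyl-2-(triisopropylsilyloxy)decalin-2,7-diene-6,9-dione | O=C1C=C(C)C(=O)[C@@]2(C)CC(O[Si](C(C)C)(C(C)C)C(C)C)=CC(C)(C)[C@@H]12
F3 | step 1 | (5βH)-6α-hydroxy-4,4,8,10β-tetramethyl-2-(triisopropylsilyloxy)decalin-2,7-dien-9-one | O[C@H]1C=C(C)C(=O)[C@@]2(C)CC(O[Si](C(C)C)(C(C)C)C(C)C)=CC(C)(C)[C@@H]12
F4 | step 1 | (5βH)-6α-(tert-butyldimethylsilyloxy)-4,4,8,10β-tetramethyl-2-(triisopropylsilyloxy)decalin-2,7-dien-9-one | CC(C)(C)[Si](C)(C)O[C@H]1C=C(C)C(=O)[C@@]2(C)CC(O[Si](C(C)C)(C(C)C)C(C)C)=CC(C)(C)[C@@H]12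
F5 | step 1 | (5βH)-6α-(tert-butyldimethylsilyloxy)-4,4,8,10β-tetramethyl-9-oxodecalin-2,7-dien-2-yl trifluoromethanesulfonate | CC(C)(C)[Si](C)(C)O[C@H]1C=C(C)C(=O)[C@@]2(C)CC(OS(=O)(=O)C(F)(F)F)=CC(C)(C)[C@@H]12
F6 | step 5 | (5βH)-6α-(tert-butyldimethylsilyloxy)-9β-ethynyl-9α-hydroxy-4,4,8α,10β-tetramethyldecalin | CC(C)(C)[Si](C)(C)O[C@H]1C[C@@H](C)[C@](O)(C#C)[C@@]2(C)CCCC(C)(C)[C@@H]12
F7 | step 12 | (5αH)-6β-acetoxy-9α-hydroxy-9β-(2-hydroxyethyl)-4,4,8α,10β-tetramethyldecalin | CC(=O)O[C@@H]1C[C@@H](C)[C@](O)(CCO)[C@@]2(C)CCCC(C)(C)[C@H]12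
F8 | step 12 | (5αH)-6β-acetoxy-9α-hydroxy-9β-(2-iodoethyl)-4,4,8α,10β-tetramethyldecalin | CC(=O)O[C@@H]1C[C@@H](C)[C@](O)(CCI)[C@@]2(C)CCCC(C)(C)[C@H]12
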